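## Retrosynthetic overview

1. **Feature used.** Oxygen sits on every second carbon of the C22 backbone (C5-OH, C7-OH, C8a-O1, C4=O, C2-O1). The target is therefore a twice cyclised, twice dehydrated 3,5,7,9-tetraoxodocosanoic acid (tetradecanoyl starter plus four C2 units). The route folds this chain instead of buying phloroglucinol.
2. **Key disconnection.** The C4a–C5 bond of the benzenoid ring (C4a-C5-C6-C7-C8-C8a) is opened as a retro-6π step to a dienylketene. The ketene (C5=C6) and the C7 oxygen are stored in the dioxinone of 8.
3. **Second ring.** The O1–C2 bond of the pyranone is opened to the acetylenic β-diketone 7 (ynone C4(=O)-C3≡C2). The ynone directs O-closure at C2 and removes the aldol folding modes.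
4. **Chain.** The C4–C4a bond comes from a keto-dioxinone dianion (C5 to C8a plus C4a) and a Weinreb ynamide (C4, C3, C2, tridecyl).
5. **Ring order.** The pyranone forms first and the benzene ring last, with no protecting groups and no redox steps.

Key step: step 4

Assumption: the target has no stereocentre and no stereogenic double bond, so the request for a single enantiomer has no bearing on the route. The chromone numbering of 11 is used for the corresponding atoms of all intermediates.

## Route

Step 1
Reactants: 1 1-pentadecyne; 2 N-methoxy-N-methylcarbamoyl chloride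
Product: 3 N-methoxy-N-methylhexadec-2-ynamide
Conditions: n-BuLi (1.05 equiv), THF, −78 °C; cannulated into 2 (1.3 equiv), THF, −78 °C to 0 °C; aq NH4Cl
Reagents that add atoms: N-methoxy-N-methylcarbamoyl chloride, CON(C)C(=O)Cl
Why: Acylation of a lithium acetylide with the Weinreb carbamoyl chloride should stop at the amide, because the acid chloride, kept in excess by inverse addition, is far more electrophilic than the product.

Step 2
Reactants: 4 2,2,6-trimethyl-4H-1,3-dioxin-4-one; 5 acetyl chloride
Product: 6 2,2-dimethyl-6-(2-oxopropyl)-4H-1,3-dioxin-4-one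
Conditions: 4 (2.0 equiv), LiHMDS (2.0 equiv), THF, −78 °C; 5 (1.0 equiv), −78 °C; 1 M HCl
Reagents that add atoms: acetyl chloride, CC(=O)Cl
Why: This is the known γ-selective C-acylation (vinylogous Claisen condensation) of the dioxinone lithium dienolate; the second equivalent of dienolate deprotonates the more acidic product and so protects it from further acylation.

Step 3
Reactants: 6 2,2-dimethyl-6-(2-oxopropyl)-4H-1,3-dioxin-4-one; 3 N-methoxy-N-methylhexadec-2-ynamide
Product: 8 2,2-dimethyl-6-[(4-oxo-6-tridecyl-4H-pyran-2-yl)methyl]-4H-1,3-dioxin-4-one, via acetylenic diketo-dioxinone 7 (not isolated)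
Conditions: 6 (1.5 equiv), LDA (3.1 equiv), THF, −78 °C; 3 (1.0 equiv), −78 to −20 °C; poured into cold 1 M HCl; crude in CH2Cl2, TfOH (1.5 equiv), 0 °C to rt; aq NaHCO3
Reagents that add atoms: none
Why: Claisen-type acylation of the keto-dioxinone 1,3-dianion at its terminal, more basic carbon by a Weinreb amide, whose chelated tetrahedral adduct survives until the acid quench and prevents over-addition, gives 7, and the strong-acid 6-endo-dig oxa-Michael closure known for acetylenic β-diketones and o-alkynoylphenols then forms the 4-pyranone, the dioxinone being stable to anhydrous strong acid because it is itself made under such conditions.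

Step 4
Reactants: 8 2,2-dimethyl-6-[(4-oxo-6-tridecyl-4H-pyran-2-yl)methyl]-4H-1,3-dioxin-4-one
Product: 11 5,7-dihydroxy-2-tridecyl-4H-chromen-4-one, via acylketene 9 (not isolated), via 4aH-dienone 10 (not isolated)
Conditions: dry PhMe (5 mM), reflux, N2 sweep to remove acetone
Reagents that add atoms: none
Why: Proposed new method: heating expels acetone from the dioxinone by the standard retro-[4+2] route to acylketene 9, whose C8 methylene (flanked by the C7 carbonyl and the pyranone) enolises so that the ketene C5=C6, the enol C7=C8 and the pyranone C8a=C4a bonds line up as a 3-hydroxy-dienylketene. A thermal disrotatory 6π electrocyclisation, which can equally be read as attack of the doubly oxygen-activated enol-ether carbon C4a on the ketene carbon C5, forms the C4a–C5 bond and closes the six-membered carbocycle to dienone 10, and transfer of the C4a proton to oxygen aromatises it to 11 with the ketene oxygen as the chelated 5-OH and the enol oxygen as the 7-OH. The closest known reaction types are the dienylketene-to-phenol closure that ends a Danheiser benzannulation, the ketene electrocyclisation onto an arene in the Conrad–Limpach and Gould–Jacobs quinolone syntheses, and the acid cyclisation of 4-arylacetoacetates to naphthalene-1,3-diols; what has not been shown is a 4-pyranone C2=C3 bond as the terminus and an enolised dioxinone-derived acylketene as the triene. The only new stereocentre (C4a of 10) is transient and is erased on aromatisation, so nothing needs to be controlled. The step needs C- over O-acylation and one folding mode out of several: a free poly-β-carbonyl chain would trap the ketene through the C8a enol oxygen to give a 4-hydroxy-2-pyranone or would fold by aldol modes, but in 8 that oxygen is already O1 of the pyranone and C2 and C4 are locked in the ring, so C4a is the only nucleophile within six-membered reach of C5. High dilution, dry solvent and removal of acetone should keep ketene dimerisation, hydration and re-addition of acetone from competing.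

## Compound list

1 | 1-pentadecyne | CCCCCCCCCCCCCC#C | starting material
2 | N-methoxy-N-methylcarbamoyl chloride | CON(C)C(=O)Cl | starting material
3 | N-methoxy-N-methylhexadec-2-ynamide | CCCCCCCCCCCCCC#CC(=O)N(C)OC | intermediate
4 | 2,2,6-trimethyl-4H-1,3-dioxin-4-one | CC1=CC(=O)OC(C)(C)O1 | starting material
5 | acetyl chloride | CC(=O)Cl | starting material
6 | 2,2-dimethyl-6-(2-oxopropyl)-4H-1,3-dioxin-4-one | CC(=O)CC1=CC(=O)OC(C)(C)O1 | intermediate
7 | 6-(2,4-dioxononadec-5-yn-1-yl)-2,2-dimethyl-4H-1,3-dioxin-4-one (acetylenic diketo-dioxinone, drawn as the diketo tautomer) | CCCCCCCCCCCCCC#CC(=O)CC(=O)CC1=CC(=O)OC(C)(C)O1 | intermediate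
8 | 2,2-dimethyl-6-[(4-oxo-6-tridecyl-4H-pyran-2-yl)methyl]-4H-1,3-dioxin-4-one | CCCCCCCCCCCCCC1=CC(=O)C=C(CC2=CC(=O)OC(C)(C)O2)O1 | intermediate
9 | 3-oxo-4-(4-oxo-6-tridecyl-4H-pyran-2-yl)but-1-en-1-one (acylketene) | O=C=CC(=O)CC1=CC(=O)C=C(CCCCCCCCCCCCC)O1 | intermediate
10 | 7-hydroxy-2-tridecyl-4aH-chromene-4,5-dione (transient dienone, racemic at C4a) | CCCCCCCCCCCCCC1=CC(=O)C2C(=O)C=C(O)C=C2O1 | intermediate
11 | 5,7-dihydroxy-2-tridecyl-4H-chromen-4-one | CCCCCCCCCCCCCc1cc(=O)c2c(O)cc(O)cc2o1 | target

## Step count and risks

Total step count: 4.
Longest linear sequence: 3 (1 → 3 → 8 → 11, or 4 → 6 → 8 → 11).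

**1. Step 4 (Proposed new method).**
- What may go wrong: pyranone C4a is only a moderate π-nucleophile. The ketene may therefore be consumed by dimerisation, or by capture of trace water followed by decarboxylation, before the C–C closure takes place.
- Fallback (known chemistry; the arene is bought and the pyranone is closed last): it sets out from 3 and comes back at 11.
  - Commercial 1,3,5-trimethoxybenzene is lithiated with n-BuLi and acylated by 3 to give 1-(2,4,6-trimethoxyphenyl)hexadec-2-yn-1-one F1.
  - Excess BBr3 in CH2Cl2 cleaves the three methyl ethers to 1-(2,4,6-trihydroxyphenyl)hexadec-2-yn-1-one F2.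
  - F2 closes to 11 by the TfOH-promoted 6-endo-dig cyclisation of o-alkynoylphenols. The two ortho hydroxyls are equivalent, so no regiochemical question arises.

**2. Step 3.**
- What may go wrong: the delocalised dianion may add in a conjugate sense to the ynamide, or deprotonate its propargylic position, instead of attacking the carbonyl. The released amine may also add to the ynone during the quench.
- Fallback (aldol addition and oxidation in place of acyl substitution): it sets out from 1 and 6 and comes back at 7.
  - The lithium acetylide of 1 is formylated with DMF to give hexadec-2-ynal F3, which can only react in the 1,2 sense.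
  - The dianion of 6 adds to F3 to give 6-(4-hydroxy-2-oxononadec-5-yn-1-yl)-2,2-dimethyl-4H-1,3-dioxin-4-one F4. F4 is racemic, and its carbinol centre is erased in the next operation.
  - Dess–Martin oxidation gives 7, which is closed with TfOH as in step 3.

**3. Step 2.**
- What may go wrong: O-acylation, α-acylation or a second acylation of the dienolate, and proton exchange with the product.
- Fallback (a neutral vinylogous nucleophile with an aldehyde, then oxidation): it sets out from 4 and comes back at 6.
  - LDA and TMSCl convert 4 into 2,2-dimethyl-6-methylidene-4-(trimethylsilyloxy)-6H-1,3-dioxine F5.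
  - A BF3·OEt2-mediated vinylogous Mukaiyama aldol reaction of F5 with acetaldehyde, strictly γ-selective, gives 6-(2-hydroxypropyl)-2,2-dimethyl-4H-1,3-dioxin-4-one F6 (racemic).
  - Dess–Martin oxidation of F6 gives 6.

## Further compounds

F1 | step 4 | 1-(2,4,6-trimethoxyphenyl)hexadec-2-yn-1-one | CCCCCCCCCCCCCC#CC(=O)c1c(OC)cc(OC)cc1OC
F2 | step 4 | 1-(2,4,6-trihydroxyphenyl)hexadec-2-yn-1-one | CCCCCCCCCCCCCC#CC(=O)c1c(O)cc(O)cc1O
F3 | step 3 | hexadec-2-ynal | CCCCCCCCCCCCCC#CC=O
F4 | step 3 | 6-(4-hydroxy-2-oxononadec-5-yn-1-yl)-2,2-dimethyl-4H-1,3-dioxin-4-one (racemic) | CCCCCCCCCCCCCC#CC(O)CC(=O)CC1=CC(=O)OC(C)(C)O1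
F5 | step 2 | 2,2-dimethyl-6-methylidene-4-(trimethylsilyloxy)-6H-1,3-dioxine | C=C1C=C(O[Si](C)(C)C)OC(C)(C)O1
F6 | step 2 | 6-(2-hydroxypropyl)-2,2-dimethyl-4H-1,3-dioxin-4-one (racemic) | CC(O)CC1=CC(=O)OC(C)(C)O1
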